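Ring A is assembled, not functionalised. Cutting its C1'–C2' and C5'–C6' bonds leaves a terminal ynone (C1' and C6', already carrying the propanoyl chain and silyl-protected ring B) and the bis(trimethylsilyl) diene of methyl α,γ-diprenylacetoacetate (C2' to C5'). The feature exploited is the alternation on ring A of oxygen at C2' and C4' with prenyl at C3' and C5', which repeats the ester carbon, α-carbon, keto carbon and γ-carbon of that keto ester. One Diels–Alder benzannulation joins the two partners, closes ring A and, after loss of methanol and the trimethylsilyl groups, delivers the fully substituted resorcinol ketone, so no arene prenylation is needed.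

Key step: step 8

Remark on stereochemistry: the target has no stereocentre and no stereogenic double bond, so it is one achiral compound and no enantioselective step is needed. The only geometry that matters on the way is the C3=C4 enol ether of the diene, planned as Z.

Remark on design: the structures of both cycloaddition partners and of the cycloaddition product were checked against the target and are used as drawn. Ring B carries a tert-butyldimethylsilyl ether so that it survives the cold dilute acid that strips the trimethylsilyl groups. The diene is made fresh and used crude and in excess.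

Step 1
Reactants: 1 methyl acetoacetate; 2 prenyl bromide (1-bromo-3-methylbut-2-ene)
Product: 4 methyl 7-methyl-3-oxooct-6-enoate, via sodium lithium dianion of methyl acetoacetate 3 (not isolated)
Conditions: NaH, THF, 0 °C; n-BuLi, 0 °C; then 2 (1 equiv), 0 °C to rt; cold 1 M HCl
Reagents that add atoms: none
Why: Weiler dianion alkylation, in which the γ-carbanion, the more basic and more nucleophilic site of the dianion, should be alkylated by the allylic bromide while the stabilised α-enolate stays untouched.

Step 2
Reactants: 4 methyl 7-methyl-3-oxooct-6-enoate; 2 prenyl bromide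
Product: 5 methyl 7-methyl-2-(3-methylbut-2-en-1-yl)-3-oxooct-6-enoate (racemic)
Conditions: K2CO3, acetone, reflux; 2 in slight deficit
Reagents that add atoms: none
Why: Acetoacetic ester alkylation of the β-keto ester monoanion at the α-carbon with a reactive allylic bromide, the slight deficit of bromide limiting double alkylation; the new C2 centre is racemic and is erased in step 3.

Step 3
Reactants: 5 methyl 7-methyl-2-(3-methylbut-2-en-1-yl)-3-oxooct-6-enoate
Product: 6 methyl 7-methyl-2-(3-methylbut-2-en-1-yl)-3-(trimethylsilyloxy)octa-2,6-dienoate (C2=C3 isomer mixture)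
Conditions: TMSCl, Et3N, toluene, rt, 2–3 d; filtration under Ar
Reagents that add atoms: chlorotrimethylsilane, C[Si](C)(C)Cl
Why: Silyl enol ether formation by amine-mediated O-silylation of the keto ester enol should give the conjugated 3-silyloxy enoate, whose C2=C3 geometry is irrelevant because this bond becomes the C2–C3 single bond of the diene.

Step 4
Reactants: 6 methyl 7-methyl-2-(3-methylbut-2-en-1-yl)-3-(trimethylsilyloxy)octa-2,6-dienoate
Product: 8 (3Z)-1-methoxy-7-methyl-2-(3-methylbut-2-enyl)-1,3-bis(trimethylsilyloxy)octa-1,3,6-triene, via lithium ester dienolate 7 (not isolated)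
Conditions: LDA, THF, −78 °C; TMSCl, −78 °C to rt; pentane, filtration under Ar; used crude at once
Reagents that add atoms: chlorotrimethylsilane, C[Si](C)(C)Cl
Why: Vinylogous (γ) deprotonation of the enoate by LDA and O-silylation of the resulting ester dienolate (silyl ketene acetal formation) should give the diene, the C4 chain settling anti to the substituted C2 (3Z) for steric reasons; the ketene acetal geometry does not matter.

Step 5
Reactants: 9 3-(4-hydroxyphenyl)propanoic acid
Product: 10 3-(4-hydroxyphenyl)-N-methoxy-N-methylpropanamide
Conditions: MeNHOMe·HCl, EDC·HCl, HOBt (cat.), N-methylmorpholine, CH2Cl2/DMF, 0 °C to rt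
Reagents that add atoms: N,O-dimethylhydroxylamine hydrochloride, CNOC.Cl
Why: Carbodiimide-mediated amide coupling to the Weinreb amide, which tolerates the free phenol because any aryl ester formed is itself aminolysed by the hydroxylamine.

Step 6
Reactants: 10 3-(4-hydroxyphenyl)-N-methoxy-N-methylpropanamide
Product: 11 3-[4-(tert-butyldimethylsilyloxy)phenyl]-N-methoxy-N-methylpropanamide
Conditions: TBSCl, imidazole, DMF, rt
Reagents that add atoms: tert-butyldimethylsilyl chloride, CC(C)(C)[Si](C)(C)Cl
Why: Standard imidazole-promoted silylation of a phenol, giving an aryl silyl ether that withstands the Grignard reagent of step 7 and the dilute acid of step 8.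

Step 7
Reactants: 11 3-[4-(tert-butyldimethylsilyloxy)phenyl]-N-methoxy-N-methylpropanamide; 12 ethynylmagnesium bromide
Product: 14 5-[4-(tert-butyldimethylsilyloxy)phenyl]pent-1-yn-3-one, via chelated tetrahedral magnesium adduct 13 (not isolated)
Conditions: 12 (0.5 M in THF, excess), THF, 0 °C to rt; inverse quench into ice-cold 1 M HCl/Et2O
Reagents that add atoms: none
Why: Weinreb ketone synthesis, in which the chelated tetrahedral adduct prevents a second addition and the inverse acidic quench protonates the released N,O-dimethylhydroxylamine before it can add to the ynone in conjugate fashion.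

Step 8
Reactants: 8 (3Z)-1-methoxy-7-methyl-2-(3-methylbut-2-enyl)-1,3-bis(trimethylsilyloxy)octa-1,3,6-triene; 14 5-[4-(tert-butyldimethylsilyloxy)phenyl]pent-1-yn-3-one
Product: 16 3-[4-(tert-butyldimethylsilyloxy)phenyl]-1-[2,4-dihydroxy-3,5-bis(3-methylbut-2-en-1-yl)phenyl]propan-1-one (gancaonin J ring-B silyl ether), via silylated cyclohexa-1,4-diene cycloadduct 15 (not isolated)
Conditions: 8 (excess), toluene (concentrated), rt to 60 °C, Ar; then 0.5 M HCl, THF, 0 °C, brief
Reagents that add atoms: none
Why: Diels–Alder benzannulation of a 1-alkoxy-1,3-bis(silyloxy)diene with an acetylenic ketone, a known route to acyl resorcinols: the electron-rich diene and the electron-poor ynone should combine in an asynchronous [4+2] cycloaddition (at the limit a Mukaiyama–Michael addition followed by collapse of the allenolate onto the silyloxycarbenium ion) to give cyclohexa-1,4-diene 15. Ring A is closed in a six-membered [4+2] mode, the C5'–C6' bond forming ahead of the C1'–C2' bond. The step needs one regiochemistry, and polarisation secures it: diene C4, the terminus with the largest HOMO coefficient, bonds to the unsubstituted β-carbon of the ynone, which puts the ester-derived oxygen ortho and the ketone-derived oxygen para to the acyl group. The (3Z) enol ether keeps the C4 chain on the outside of the s-cis diene and the C2 prenyl group disfavours the s-trans conformer, so the reactive conformation should be reachable despite the double substitution. On cold dilute acid the mixed silyl methyl ketal at C2' should lose its silyl group and then methanol, the C4' silyl enol ether should hydrolyse and the dienone should tautomerise irreversibly to the arene, while the aryl tert-butyldimethylsilyl ether and both prenyl groups should stay intact. No stereocentre is created, since the two sp3 ring carbons of 15 are erased on aromatisation.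

Step 9
Reactants: 16 gancaonin J ring-B tert-butyldimethylsilyl ether
Product: 17 gancaonin J, 1-[2,4-dihydroxy-3,5-bis(3-methylbut-2-en-1-yl)phenyl]-3-(4-hydroxyphenyl)propan-1-one
Conditions: TBAF, AcOH, THF, 0 °C
Reagents that add atoms: none
Why: Fluoride-mediated cleavage of an aryl silyl ether, buffered with acetic acid so that the resorcinol ketone is not held as a phenoxide and the prenyl groups see neither strong acid nor strong base.

Compound list
1 | methyl acetoacetate | COC(=O)CC(C)=O | starting material
2 | prenyl bromide (1-bromo-3-methylbut-2-ene) | CC(C)=CCBr | starting material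
3 | sodium lithium dianion of methyl acetoacetate | COC(=O)[CH-]C(=O)[CH2-].[Na+].[Li+] | intermediate
4 | methyl 7-methyl-3-oxooct-6-enoate | COC(=O)CC(=O)CCC=C(C)C | intermediate
5 | methyl 7-methyl-2-(3-methylbut-2-en-1-yl)-3-oxooct-6-enoate (racemic) | COC(=O)C(CC=C(C)C)C(=O)CCC=C(C)C | intermediate
6 | methyl 7-methyl-2-(3-methylbut-2-en-1-yl)-3-(trimethylsilyloxy)octa-2,6-dienoate (C2=C3 isomer mixture, geometry immaterial) | COC(=O)C(CC=C(C)C)=C(O[Si](C)(C)C)CCC=C(C)C | intermediate
7 | lithium (3Z)-1-methoxy-7-methyl-2-(3-methylbut-2-enyl)-3-(trimethylsilyloxy)octa-1,3,6-trien-1-olate (ester dienolate) | CC(C)=CC/C=C(O[Si](C)(C)C)/C(CC=C(C)C)=C(OC)[O-].[Li+] | intermediate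
8 | (3Z)-1-methoxy-7-methyl-2-(3-methylbut-2-enyl)-1,3-bis(trimethylsilyloxy)octa-1,3,6-triene (ketene acetal geometry immaterial) | CC(C)=CC/C=C(O[Si](C)(C)C)/C(CC=C(C)C)=C(OC)O[Si](C)(C)C | intermediate
9 | 3-(4-hydroxyphenyl)propanoic acid | O=C(O)CCc1ccc(O)cc1 | starting material
10 | 3-(4-hydroxyphenyl)-N-methoxy-N-methylpropanamide | CON(C)C(=O)CCc1ccc(O)cc1 | intermediate
11 | 3-[4-(tert-butyldimethylsilyloxy)phenyl]-N-methoxy-N-methylpropanamide | CON(C)C(=O)CCc1ccc(O[Si](C)(C)C(C)(C)C)cc1 | intermediate
12 | ethynylmagnesium bromide | C#C[Mg]Br | starting material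
13 | bromomagnesium 5-[4-(tert-butyldimethylsilyloxy)phenyl]-3-[methoxy(methyl)amino]pent-1-yn-3-olate (chelated tetrahedral adduct, racemic) | C#CC(O[Mg]Br)(N(C)OC)CCc1ccc(O[Si](C)(C)C(C)(C)C)cc1 | intermediate
14 | 5-[4-(tert-butyldimethylsilyloxy)phenyl]pent-1-yn-3-one | C#CC(=O)CCc1ccc(O[Si](C)(C)C(C)(C)C)cc1 | intermediate
15 | 1-[6-methoxy-3,5-bis(3-methylbut-2-en-1-yl)-4,6-bis(trimethylsilyloxy)cyclohexa-1,4-dien-1-yl]-3-[4-(tert-butyldimethylsilyloxy)phenyl]propan-1-one (racemic diastereomer mixture, both centres erased on aromatisation) | COC1(O[Si](C)(C)C)C(CC=C(C)C)=C(O[Si](C)(C)C)C(CC=C(C)C)C=C1C(=O)CCc1ccc(O[Si](C)(C)C(C)(C)C)cc1 | intermediate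
16 | 3-[4-(tert-butyldimethylsilyloxy)phenyl]-1-[2,4-dihydroxy-3,5-bis(3-methylbut-2-en-1-yl)phenyl]propan-1-one | CC(C)=CCc1cc(C(=O)CCc2ccc(O[Si](C)(C)C(C)(C)C)cc2)c(O)c(CC=C(C)C)c1O | intermediate
17 | gancaonin J, 1-[2,4-dihydroxy-3,5-bis(3-methylbut-2-en-1-yl)phenyl]-3-(4-hydroxyphenyl)propan-1-one (achiral) | CC(C)=CCc1cc(C(=O)CCc2ccc(O)cc2)c(O)c(CC=C(C)C)c1O | target

Total step count: 9 (steps 1–4 for the diene, steps 5–7 for the ynone, step 8 to join them, step 9 to deprotect).
Longest linear sequence: 6 steps (1, 2, 3, 4, 8, 9).

Steps most likely to fail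

Step 8. The doubly substituted diene may add to the ynone only slowly, the reaction may stop at open-chain conjugate adducts after silyl transfer, or the diene may be protodesilylated before it reacts. The fallback sets out from 4 (with 14) and leaves the α-carbon free, which gives a 4-monosubstituted diene of the commonest type. Compound 4 would be silylated as in step 3 to methyl 7-methyl-3-(trimethylsilyloxy)octa-2,6-dienoate F1, deprotonated with LDA to its lithium ester dienolate F2 and silylated to (3Z)-1-methoxy-7-methyl-1,3-bis(trimethylsilyloxy)octa-1,3,6-triene F3. Cycloaddition of this diene with 14 under the conditions of step 8 should pass through the cyclohexa-1,4-diene cycloadduct F4 and give, after the same acidic work-up, 3-[4-(tert-butyldimethylsilyloxy)phenyl]-1-[2,4-dihydroxy-5-(3-methylbut-2-en-1-yl)phenyl]propan-1-one F5. C-Prenylation of this resorcinol ketone with 2 (DBU, dry THF, rt) can reach carbon only at C3', the position between the two oxygens, because C5' is occupied and C6' is not activated. O-Prenylated material would have to be separated. The fallback comes back to the route at 16.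

Step 4. γ-Deprotonation of the tetrasubstituted enol ether may be incomplete, silyl groups may migrate in the lithium dienolate, and the ketene acetal may hydrolyse during isolation. The fallback sets out from 5 and installs both silyl groups in one operation by soft enolisation with TMSOTf and Et3N in Et2O at 0 °C, with no strong base and no lithium dienolate. Only the C4 hydrogens can give a conjugated ketene acetal, so the same diene is expected. It comes back to the route at 8 and makes no compound outside the list (F0).

Step 7. The released hydroxylamine or a second acetylide may add in conjugate fashion to the new ynone during reaction or quench, and the terminal ynone may oligomerise on concentration. The fallback sets out from 11 and forms the ketone in an amine-free oxidation. DIBAL-H (THF, −78 °C) should reduce the Weinreb amide through the aluminium-chelated hemiaminal diisobutylaluminium 3-[4-(tert-butyldimethylsilyloxy)phenyl]-1-[methoxy(methyl)amino]propan-1-olate F6 to 3-[4-(tert-butyldimethylsilyloxy)phenyl]propanal F7. Addition of 12 (THF, 0 °C) should give racemic 5-[4-(tert-butyldimethylsilyloxy)phenyl]pent-1-yn-3-ol F8. Oxidation of this propargylic alcohol with activated MnO2 in CH2Cl2 comes back to the route at 14.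

Further compounds
F1 | step 8 | methyl 7-methyl-3-(trimethylsilyloxy)octa-2,6-dienoate (C2=C3 isomer mixture) | COC(=O)C=C(O[Si](C)(C)C)CCC=C(C)C
F2 | step 8 | lithium (3Z)-1-methoxy-7-methyl-3-(trimethylsilyloxy)octa-1,3,6-trien-1-olate | CC(C)=CC/C=C(O[Si](C)(C)C)/C=C(OC)[O-].[Li+]
F3 | step 8 | (3Z)-1-methoxy-7-methyl-1,3-bis(trimethylsilyloxy)octa-1,3,6-triene | CC(C)=CC/C=C(O[Si](C)(C)C)/C=C(OC)O[Si](C)(C)C
F4 | step 8 | 1-[6-methoxy-3-(3-methylbut-2-en-1-yl)-4,6-bis(trimethylsilyloxy)cyclohexa-1,4-dien-1-yl]-3-[4-(tert-butyldimethylsilyloxy)phenyl]propan-1-one (racemic diastereomer mixture) | COC1(O[Si](C)(C)C)C=C(O[Si](C)(C)C)C(CC=C(C)C)C=C1C(=O)CCc1ccc(O[Si](C)(C)C(C)(C)C)cc1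
F5 | step 8 | 3-[4-(tert-butyldimethylsilyloxy)phenyl]-1-[2,4-dihydroxy-5-(3-methylbut-2-en-1-yl)phenyl]propan-1-one | CC(C)=CCc1cc(C(=O)CCc2ccc(O[Si](C)(C)C(C)(C)C)cc2)c(O)cc1O
F0 | step 4 | none | none
F6 | step 7 | diisobutylaluminium 3-[4-(tert-butyldimethylsilyloxy)phenyl]-1-[methoxy(methyl)amino]propan-1-olate (racemic) | CON(C)C(O[Al](CC(C)C)CC(C)C)CCc1ccc(O[Si](C)(C)C(C)(C)C)cc1
F7 | step 7 | 3-[4-(tert-butyldimethylsilyloxy)phenyl]propanal | O=CCCc1ccc(O[Si](C)(C)C(C)(C)C)cc1
F8 | step 7 | 5-[4-(tert-butyldimethylsilyloxy)phenyl]pent-1-yn-3-ol (racemic) | C#CC(O)CCc1ccc(O[Si](C)(C)C(C)(C)C)cc1
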